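All runs are simulated for an exercise, noise included.

- The question is which species holds the largest fraction of the substrate charged after 20 h in dusk, autumn and summer, and what fraction single product holds in dusk.

| flask | substrate | partner | scavenger | remark | time |
|---|---|---|---|---|---|
| north-east | 14 mM | 2.5 equiv | 1.8 equiv | run made earlier |  |
| south-east | 28 mM | 2.5 equiv | 1.2 equiv | run made earlier |  |
| dusk | 14 mM | 2.50 equiv | 1.20 equiv |  | 20 h |
| autumn | 14 mM | 1.00 equiv | 1.20 equiv |  | 20 h |
| summer | 14 mM | 0.800 equiv | 1.20 equiv |  | 20 h |

| run | time / h | single product / % | tris adduct / % |
|---|---|---|---|
| north-east | 1.00 | 30.6 | 0 |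
| north-east | 2.00 | 38.5 | 3.0 |
| north-east | 3.00 | 37.8 | 6.3 |
| north-east | 6.00 | 32.0 | 19.3 |
| north-east | 12.0 | 18.3 | 35.1 |
| south-east | 1.00 | 36.4 | 2.3 |
| south-east | 2.00 | 34.2 | 10.8 |
| south-east | 3.00 | 26.4 | 18.8 |
| south-east | 6.00 | 12.0 | 38.8 |
| south-east | 12.0 | 4.3 | 54.2 |

(scatter of a reading: 1 percentage point)

- the numbers in the tables scatter with a standard deviation of 1 percentage point

- which of these holds the largest part of the substrate at the end of dusk (tris adduct / bis adduct / substrate / single product)
- which of these holds the largest part of the substrate at the end of autumn (tris adduct / bis adduct / substrate / single product)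
- which of these holds the largest part of the substrate at the end of summer (tris adduct / bis adduct / substrate / single product)
- amount of single product at the end of dusk, in percent of the substrate charged

- Let x be a species' fraction of the substrate charged, y the partner's amount per substrate charged, and c the substrate concentration at the start. A bimolecular step then reads dx/dt = −k·c·x·y, so if every step is bimolecular, flasks with equal equivalents follow one curve in c·t.
- The two runs can be held against this. North-east at 6.00 h shows tris adduct 19.3% and south-east at 3.00 h shows 18.8%, with twice the concentration. Single product in that pair differs by 5.6 points, but north-east also carries 1.8 equiv of scavenger.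
- Dusk shares 2.50 equiv of partner and 1.20 equiv of scavenger with south-east, so south-east serves as its clock. The south-east-equivalent time, t·c divided by the 28 mM of south-east, is 10.0 h for dusk at 20 h.
- That time falls between the south-east readings at 6.00 h and 12.0 h. Treating the late loss of single product as pseudo-first-order, x = x(start)·exp(−λt), these readings give λ = 0.171 h⁻¹. This reckoning therefore puts single product in dusk at 6.05%, a figure that carries the scatter of the readings.
- The forecast names tris adduct for dusk, single product for autumn and substrate for summer, with 6.5% of single product in dusk, slightly above this reckoning. Its ground: “Doubling the concentration roughly halves the time”.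

    substrate + partner → single product + released group (k = 0.00440 M⁻¹ s⁻¹)
    partner + single product → bis adduct + released group (k = 0.00380 M⁻¹ s⁻¹)
    partner + bis adduct → tris adduct + released group (k = 0.00230 M⁻¹ s⁻¹)
    substrate + released group ⇌ idle adduct, settled at all times (K = 770 M⁻¹)
    scavenger + released group → scavenged by-product (k = 1.40 M⁻¹ s⁻¹)

- Autumn ends with single product 39.2% over substrate 34.1%, and summer with substrate 43.0% over single product 38.3%. In dusk, half of the first step's turnover up to 20 h was done by 1.21 h and of the second's by 3.82 h; at 10.0 h scavenger stood at 0% of its own charge and idle adduct held 14.0% of the substrate charged. At 20.0 h dusk holds tris adduct 50.2%, more than bis adduct 27.5% and idle adduct 13.0% together, with single product 7.78%. Dusk read at 8.0 h stands at 4.00 h on the south-east clock, where the readings give 20.3% of single product; the flask gives 20.9%.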